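The 14-membered carbocycle is cut at C7–C8 (cembrane numbering). The quaternary C8 carries CH3, OOH and the (E)-C6=C7 alkenyl group, so it can be traced back to a methyl ketone carbon that gains a peroxide oxygen and then an alkenyl carbon. A single Lewis-acid step is planned to ionise a C8 peroxyketal, join C7 to C8, close the macrocycle, create the C8 stereocentre and leave the O–O bond in place. Its precursor is an open-chain δ-lactone (ring C15–C16–O–C3–C2–C1; C1, C3, C4 and C15 set) bearing a C8 methoxy silylperoxy ketal on the C1 arm and an (E)-alkenyltrifluoroborate at C7 on the C3 arm, with C11=C12 still an alkene.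

Key step: step 21

Remark on numbering: positions are given in cembrane numbering (ring C1–C14; C15 on C1 bears methyl C17 and carbonyl C16; methyls C18, C19, C20 sit on C4, C8, C12); "oxan-2-one" is tetrahydropyran-2-one.
Remark on the precursor: the C4 hydroxyl is carried as a triethylsilyl ether so that no free OH meets BF3, and the hydroperoxide is carried as a tert-butyldimethylsilyl peroxide so that it survives bifluoride.
Remark on C8: compounds 28–32 are mixtures of C8 epimers, which is without consequence because C8 becomes planar in step 21.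
Remark on order: the lactone is closed only after the alkyne is in place, and boron is introduced only after the peroxide, because acetylides attack lactones and hydrogen peroxide oxidises C–B bonds.

Step 1
Reactants: 1 pentane-2,4-dione; 2 1-bromobut-2-yne
Product: 4 hept-5-yn-2-one, via alkylated diketone 3 (not isolated)
Conditions: K2CO3, EtOH, reflux
Reagents that add atoms: none
Why: Deacetylative C-alkylation of a 1,3-diketone: the potassium enolate is alkylated by the propargylic bromide and the 3-substituted diketone then undergoes retro-Claisen cleavage by ethanol in the same pot, giving the methyl ketone (C8–C12, C19, C20).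

Step 2
Reactants: 4 hept-5-yn-2-one
Product: 5 6,6-dimethoxyhept-2-yne
Conditions: HC(OMe)3, MeOH, TsOH (cat.), rt
Reagents that add atoms: trimethyl orthoformate COC(OC)OC; methanol CO
Why: Acid-catalysed ketalisation driven by the orthoformate; the acyclic dimethyl ketal is chosen because it can later be exchanged directly with hydrogen peroxide.

Step 3
Reactants: 5 6,6-dimethoxyhept-2-yne
Product: 7 (2E)-2-iodo-6,6-dimethoxyhept-2-ene, via alkenylzirconocene 6 (not isolated)
Conditions: Cp2Zr(H)Cl, THF, rt → 45 °C; I2, 0 °C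
Reagents that add atoms: iodine II
Why: Hydrozirconation (syn addition) of the 2-alkyne equilibrates with excess reagent to the less hindered methyl-bearing alkenylzirconium, and iodinolysis with retention should give the (E)-2-iodoalkene that fixes the later C11=C12 geometry.

Step 4
Reactants: 8 5,6-dihydro-2H-pyran-2-one; 9 potassium trifluoro(vinyl)borate
Product: 10 (4R)-4-ethenyloxan-2-one
Conditions: [Rh(cod)2]PF6 (3 mol%), (R)-BINAP, toluene/H2O, 100 °C
Reagents that add atoms: none
Why: Hayashi–Miyaura rhodium-catalysed asymmetric 1,4-addition of an alkenylboron reagent to an unsaturated lactone; (R)-BINAP should direct the vinyl group to the face that gives the (4R)-lactone (the future C1), by analogy with aryl additions to the same lactone.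

Step 5
Reactants: 10 (4R)-4-ethenyloxan-2-one
Product: 12 (3S,4S)-4-ethenyl-3-methyloxan-2-one, via lithium enolate 11 (not isolated)
Conditions: LiN(iPr)2, THF, −78 °C; MeI, −78 → −30 °C
Reagents that add atoms: iodomethane CI
Why: Kinetic alkylation of the lactone enolate, in which iodomethane should approach anti to the neighbouring vinyl group and so set the C15 methyl trans to the C1 substituent (also the thermodynamically preferred diequatorial arrangement).

Step 6
Reactants: 12 (3S,4S)-4-ethenyl-3-methyloxan-2-one
Product: 13 hydroxy dimethylamide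
Conditions: Me2NH·HCl, AlMe3, CH2Cl2, 0 °C → rt
Reagents that add atoms: dimethylamine hydrochloride CNC.Cl
Why: Aluminium-amide aminolysis of the lactone (Weinreb-type) frees C3 as a primary alcohol and stores C16 as a dimethylamide that tolerates the next steps and later acts as the internal oxygen nucleophile; no stereocentre is touched.

Step 7
Reactants: 13 hydroxy dimethylamide
Product: 14 amide aldehyde
Conditions: Dess–Martin periodinane, NaHCO3, CH2Cl2, 0 °C → rt
Reagents that add atoms: none
Why: Dess–Martin oxidation of the primary alcohol to the C3 aldehyde under buffered conditions; the carbon next to the new carbonyl is a CH2, so nothing can epimerise.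

Step 8
Reactants: 14 amide aldehyde; 15 2-(triphenylphosphoranylidene)propanal
Product: 16 (E)-enal amide
Conditions: toluene, 90 °C
Reagents that add atoms: none
Why: Wittig olefination with a stabilised formyl ylide, which should give the (E)-trisubstituted enal (C3=C4 with the C18 methyl and C5 as CHO) and leaves the amide alone.

Step 9
Reactants: 16 (E)-enal amide
Product: 17 allylic alcohol amide
Conditions: NaBH4, CeCl3·7H2O, MeOH, 0 °C
Reagents that add atoms: none
Why: Luche 1,2-reduction of the enal to the primary allylic alcohol; the amide and the vinyl group are inert.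

Step 10
Reactants: 17 allylic alcohol amide
Product: 18 allylic bromide amide
Conditions: CBr4, PPh3, CH2Cl2, 0 °C
Reagents that add atoms: carbon tetrabromide BrC(Br)(Br)Br
Why: Appel bromination of the primary allylic alcohol, which at low temperature should proceed without allylic transposition.

Step 11
Reactants: 18 allylic bromide amide; 19 ethynyltrimethylsilane
Product: 20 skipped enyne amide
Conditions: CuI (20 mol%), K2CO3, Bu4NI (cat.), DMF, rt
Reagents that add atoms: none
Why: Copper-catalysed coupling of a terminal alkyne with a primary allylic halide, which should substitute directly at the unhindered CH2 (C5) and so attach C6 and C7 as a silyl-capped alkyne.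

Step 12
Reactants: 20 skipped enyne amide
Product: 21 (3S,4S)-epoxy amide
Conditions: L-fructose-derived Shi ketone (30 mol%), KHSO5 (as 2KHSO5·KHSO4·K2SO4), K2CO3, Bu4NHSO4, MeCN/CH2(OMe)2, aq. Na2B4O7 buffer, 0 °C
Reagents that add atoms: potassium peroxymonosulfate [K+].[O-]S(=O)(=O)OO
Why: Shi asymmetric epoxidation: the trisubstituted C3=C4 alkene reacts much faster than the monosubstituted vinyl group or the alkyne, and the L-fructose-derived ketone should deliver oxygen through the usual spiro transition state to give the (3S,4S)-epoxide.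

Step 13
Reactants: 21 (3S,4S)-epoxy amide
Product: 23 hydroxy lactone, via iminium lactone 22 (not isolated)
Conditions: CSA (1.2 equiv), CH2Cl2, 0 °C; then H2O
Reagents that add atoms: water O
Why: Acid-promoted intramolecular epoxide opening by the amide oxygen (6-exo attack at the secondary C3 with inversion, favoured over 7-endo attack at C4) followed by hydrolysis of the iminium lactone, so that C3 becomes (R), C4 keeps its oxygen with retention as the (S)-tertiary alcohol and the δ-lactone is closed.

Step 14
Reactants: 23 hydroxy lactone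
Product: 24 C4 triethylsilyl ether
Conditions: TESOTf, 2,6-lutidine, CH2Cl2, −78 → 0 °C
Reagents that add atoms: triethylsilyl trifluoromethanesulfonate CC[Si](CC)(CC)OS(=O)(=O)C(F)(F)F
Why: Silylation of the tertiary alcohol with a silyl triflate; the ether keeps a free hydroxyl, and the strong Brønsted acid it would form with BF3, out of the later cyclisation.

Step 15
Reactants: 24 C4 triethylsilyl ether; 7 (2E)-2-iodo-6,6-dimethoxyhept-2-ene
Product: 26 coupled dimethyl ketal, via B-alkylborane 25 (not isolated)
Conditions: 9-BBN, THF, rt; then 7, PdCl2(dppf) (5 mol%), AsPh3, Cs2CO3, DMF/H2O, rt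
Reagents that add atoms: none
Why: B-alkyl Suzuki–Miyaura coupling: 9-BBN hydroborates the monosubstituted alkene much faster than the silylated alkyne or the lactone, and the alkylborane couples with the vinyl iodide with retention to give the (E)-C11=C12 alkene and the full C8–C14 chain; partial loss of the alkynyl silyl group in the basic medium would be harmless.

Step 16
Reactants: 26 coupled dimethyl ketal
Product: 27 terminal alkyne ketal
Conditions: AgNO3 (10 mol%), 2,6-lutidine, acetone/H2O, rt
Reagents that add atoms: none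
Why: Silver-catalysed protodesilylation cleaves only the C(sp)–Si bond, so the tertiary silyl ether, the ketal and the lactone should survive these near-neutral conditions.

Step 17
Reactants: 27 terminal alkyne ketal
Product: 28 C8 methoxy hydroperoxy ketal
Conditions: H2O2 (anhydrous, in Et2O), CSA (cat.), 0 °C; NaHCO3
Reagents that add atoms: hydrogen peroxide OO
Why: Acid-catalysed perhydrolysis of the dimethyl ketal, in which the methoxycarbenium ion is trapped by hydrogen peroxide to give the 1-methoxy hydroperoxide; C8 forms as both epimers, which does not matter.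

Step 18
Reactants: 28 C8 methoxy hydroperoxy ketal
Product: 29 C8 methoxy silylperoxy ketal
Conditions: TBSCl, imidazole, DMF, 0 °C
Reagents that add atoms: tert-butyldimethylsilyl chloride CC(C)(C)[Si](C)(C)Cl
Why: O-Silylation of the hydroperoxide, which is far more accessible than any other position; the bulky silyl peroxide is chosen to withstand bifluoride and to shield the distal peroxide oxygen from Lewis acid.

Step 19
Reactants: 29 C8 methoxy silylperoxy ketal
Product: 30 (E)-alkenyl pinacol boronate
Conditions: pinacolborane, Cy2BH (10 mol%), THF, rt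
Reagents that add atoms: pinacolborane B1OC(C)(C)C(C)(C)O1
Why: Dialkylborane-catalysed hydroboration of the terminal alkyne (syn, anti-Markovnikov) should give the (E)-alkenylboronate; pinacolborane is a weak hydride donor, so lactone, trisubstituted alkene and hindered silyl peroxide are expected to survive.

Step 20
Reactants: 30 (E)-alkenyl pinacol boronate
Product: 31 potassium (E)-alkenyltrifluoroborate (cyclisation precursor)
Conditions: KHF2 (aq.), MeCN, 0 °C, short contact
Reagents that add atoms: potassium hydrogen difluoride [K+].F[H-]F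
Why: Standard conversion of a boronic ester into the trifluoroborate salt; brief exposure at 0 °C and the hindered silicon centres should keep the silyl peroxide and the tertiary silyl ether intact, and the salt is purified by extraction into acetone and not on silica.

Step 21
Reactants: 31 potassium (E)-alkenyltrifluoroborate
Product: 34 macrocyclic C8 silyl peroxide, via alkenyldifluoroborane 32 (not isolated), via peroxycarbenium zwitterion 33 (not isolated)
Conditions: BF3·OEt2 (3 equiv), 18-crown-6, CH2Cl2, −78 → −40 °C, 31 added by syringe pump to 1 mM; aq. NaHCO3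
Reagents that add atoms: none
Why: Proposed new method: BF3 first takes fluoride from the trifluoroborate to give the alkenyldifluoroborane, whose boron (or excess BF3) then takes methoxide from the C8 ketal, leaving a carbenium ion stabilised by the silylperoxy oxygen; C7 attacks C8, the β-boryl cation at C6 loses boron and the (E)-C6=C7 alkene is restored in place (ipso substitution). The closest known reactions are Lewis-acid allylation of peroxycarbenium ions generated from monoperoxyketals and BF3-promoted addition of alkenyltrifluoroborates to oxocarbenium ions. The 14-membered carbocycle closes exo at C8 (the C=O+ bond stays outside the ring) and endo with respect to the alkenyl unit. The new C8 centre can be controlled only by the conformation of the closing ring, in which the lactone, the two (E)-alkenes and the C4 silyl ether should favour peripheral attack on one face of the planar cation; the (8S) isomer is required and its epimer would be removed by chromatography. The step also needs C–C bond formation to outrun Criegee- or Hock-type peroxide rearrangement, attack by C11=C12 and oligomerisation: the bulky silyl group disfavours coordination at the distal peroxide oxygen, C11=C12 could reach C8 only through four- or five-membered closures, the C4 hydroxyl is masked, and the reaction is run cold at high dilution.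

Step 22
Reactants: 34 macrocyclic C8 silyl peroxide
Product: 35 11,12-epoxide
Conditions: L-fructose-derived Shi ketone (30 mol%), KHSO5 (as 2KHSO5·KHSO4·K2SO4), K2CO3, Bu4NHSO4, MeCN/CH2(OMe)2, aq. Na2B4O7 buffer, 0 °C
Reagents that add atoms: potassium peroxymonosulfate [K+].[O-]S(=O)(=O)OO
Why: Shi epoxidation of the only trisubstituted alkene (C6=C7 is disubstituted, flanked by two quaternary carbons and deactivated by the allylic peroxide); the L-fructose-derived ketone should deliver oxygen to the face that gives the (11S,12S)-epoxide.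

Step 23
Reactants: 35 11,12-epoxide
Product: 36 CNP0297487.4
Conditions: Bu4NF, AcOH (1:1), THF, 0 °C → rt
Reagents that add atoms: none
Why: Fluoride cleavage of the silyl peroxide and the tertiary silyl ether under acetic acid buffering, which keeps the hydroperoxide protonated so that it should not open the nearby epoxide or the lactone.

Compound list
1 | pentane-2,4-dione | CC(=O)CC(C)=O | starting material
2 | 1-bromobut-2-yne | CC#CCBr | starting material
3 | 3-(but-2-yn-1-yl)pentane-2,4-dione (not isolated) | CC#CCC(C(C)=O)C(C)=O | intermediate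
4 | hept-5-yn-2-one | CC#CCCC(C)=O | intermediate
5 | 6,6-dimethoxyhept-2-yne | CC#CCCC(C)(OC)OC | intermediate
6 | chlorobis(cyclopentadienyl)[(2E)-6,6-dimethoxyhept-2-en-2-yl]zirconium (not isolated) | C/C(=C\CCC(C)(OC)OC)[Zr](Cl)(C1C=CC=C1)C1C=CC=C1 | intermediate
7 | (2E)-2-iodo-6,6-dimethoxyhept-2-ene | C/C(I)=C\CCC(C)(OC)OC | intermediate
8 | 5,6-dihydro-2H-pyran-2-one | O=C1C=CCCO1 | starting material
9 | potassium trifluoro(vinyl)borate | C=C[B-](F)(F)F.[K+] | starting material
10 | (4R)-4-ethenyloxan-2-one | O=C1C[C@H](C=C)CCO1 | intermediate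
11 | lithium enolate of 10 (not isolated) | [Li]OC1=C[C@H](C=C)CCO1 | intermediate
12 | (3S,4S)-4-ethenyl-3-methyloxan-2-one | C[C@@H]1C(=O)OCC[C@H]1C=C | intermediate
13 | (2S,3S)-3-ethenyl-5-hydroxy-N,N,2-trimethylpentanamide | C[C@H](C(=O)N(C)C)[C@H](C=C)CCO | intermediate
14 | (2S,3S)-3-ethenyl-N,N,2-trimethyl-5-oxopentanamide | C[C@H](C(=O)N(C)C)[C@H](C=C)CC=O | intermediate
15 | 2-(triphenylphosphoranylidene)propanal | CC(C=O)=P(c1ccccc1)(c1ccccc1)c1ccccc1 | starting material
16 | (2S,3S,5E)-3-ethenyl-N,N,2,6-tetramethyl-7-oxohept-5-enamide | C[C@H](C(=O)N(C)C)[C@H](C=C)C/C=C(\C)C=O | intermediate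
17 | (2S,3S,5E)-3-ethenyl-7-hydroxy-N,N,2,6-tetramethylhept-5-enamide | C[C@H](C(=O)N(C)C)[C@H](C=C)C/C=C(\C)CO | intermediate
18 | (2S,3S,5E)-7-bromo-3-ethenyl-N,N,2,6-tetramethylhept-5-enamide | C[C@H](C(=O)N(C)C)[C@H](C=C)C/C=C(\C)CBr | intermediate
19 | ethynyltrimethylsilane | C#C[Si](C)(C)C | starting material
20 | (2S,3S,5E)-3-ethenyl-N,N,2,6-tetramethyl-9-(trimethylsilyl)non-5-en-8-ynamide | C[C@H](C(=O)N(C)C)[C@H](C=C)C/C=C(\C)CC#C[Si](C)(C)C | intermediate
21 | (2S,3S)-3-ethenyl-N,N,2-trimethyl-4-{(2S,3S)-3-methyl-3-[3-(trimethylsilyl)prop-2-yn-1-yl]oxiran-2-yl}butanamide | C[C@H](C(=O)N(C)C)[C@H](C=C)C[C@@H]1O[C@@]1(C)CC#C[Si](C)(C)C | intermediate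
22 | N,N-dimethyliminium form of lactone 23 (C16=N+Me2 in place of C16=O; not isolated) | C[C@@H]1C(=[N+](C)C)O[C@H](C[C@H]1C=C)[C@@](C)(O)CC#C[Si](C)(C)C | intermediate
23 | (3S,4S,6R)-4-ethenyl-6-[(2S)-2-hydroxy-5-(trimethylsilyl)pent-4-yn-2-yl]-3-methyloxan-2-one | C[C@@H]1C(=O)O[C@H](C[C@H]1C=C)[C@@](C)(O)CC#C[Si](C)(C)C | intermediate
24 | (3S,4S,6R)-4-ethenyl-3-methyl-6-[(2S)-2-[(triethylsilyl)oxy]-5-(trimethylsilyl)pent-4-yn-2-yl]oxan-2-one | C[C@@H]1C(=O)O[C@H](C[C@H]1C=C)[C@@](C)(O[Si](CC)(CC)CC)CC#C[Si](C)(C)C | intermediate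
25 | 9-BBN adduct of 24: (3S,4R,6R)-4-[2-(9-borabicyclo[3.3.1]nonan-9-yl)ethyl] analogue (not isolated) | C[C@@H]1C(=O)O[C@H](C[C@H]1CCB1C2CCCC1CCC2)[C@@](C)(O[Si](CC)(CC)CC)CC#C[Si](C)(C)C | intermediate
26 | (3S,4R,6R)-4-[(3E)-7,7-dimethoxy-3-methyloct-3-en-1-yl]-3-methyl-6-[(2S)-2-[(triethylsilyl)oxy]-5-(trimethylsilyl)pent-4-yn-2-yl]oxan-2-one | C[C@@H]1C(=O)O[C@H](C[C@H]1CC/C(C)=C/CCC(C)(OC)OC)[C@@](C)(O[Si](CC)(CC)CC)CC#C[Si](C)(C)C | intermediate
27 | (3S,4R,6R)-4-[(3E)-7,7-dimethoxy-3-methyloct-3-en-1-yl]-3-methyl-6-[(2S)-2-[(triethylsilyl)oxy]pent-4-yn-2-yl]oxan-2-one | C[C@@H]1C(=O)O[C@H](C[C@H]1CC/C(C)=C/CCC(C)(OC)OC)[C@@](C)(O[Si](CC)(CC)CC)CC#C | intermediate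
28 | (3S,4R,6R)-4-[(3E)-7-hydroperoxy-7-methoxy-3-methyloct-3-en-1-yl]-3-methyl-6-[(2S)-2-[(triethylsilyl)oxy]pent-4-yn-2-yl]oxan-2-one (both C8 epimers) | C[C@@H]1C(=O)O[C@H](C[C@H]1CC/C(C)=C/CCC(C)(OC)OO)[C@@](C)(O[Si](CC)(CC)CC)CC#C | intermediate
29 | tert-butyldimethylsilyl peroxide of 28 (both C8 epimers) | C[C@@H]1C(=O)O[C@H](C[C@H]1CC/C(C)=C/CCC(C)(OC)OO[Si](C)(C)C(C)(C)C)[C@@](C)(O[Si](CC)(CC)CC)CC#C | intermediate
30 | (3S,4R,6R)-4-{(3E)-7-[(tert-butyldimethylsilyl)peroxy]-7-methoxy-3-methyloct-3-en-1-yl}-3-methyl-6-[(2S,4E)-5-(4,4,5,5-tetramethyl-1,3,2-dioxaborolan-2-yl)-2-[(triethylsilyl)oxy]pent-4-en-2-yl]oxan-2-one | C[C@@H]1C(=O)O[C@H](C[C@H]1CC/C(C)=C/CCC(C)(OC)OO[Si](C)(C)C(C)(C)C)[C@@](C)(O[Si](CC)(CC)CC)C/C=C/B1OC(C)(C)C(C)(C)O1 | intermediate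
31 | potassium (E)-alkenyltrifluoroborate corresponding to 30 (BF3K in place of the pinacol boronate) | C[C@@H]1C(=O)O[C@H](C[C@H]1CC/C(C)=C/CCC(C)(OC)OO[Si](C)(C)C(C)(C)C)[C@@](C)(O[Si](CC)(CC)CC)C/C=C/[B-](F)(F)F.[K+] | intermediate
32 | (E)-alkenyldifluoroborane corresponding to 31 (not isolated) | C[C@@H]1C(=O)O[C@H](C[C@H]1CC/C(C)=C/CCC(C)(OC)OO[Si](C)(C)C(C)(C)C)[C@@](C)(O[Si](CC)(CC)CC)C/C=C/B(F)F | intermediate
33 | C8 silylperoxycarbenium ion paired with the alkenyl(methoxy)difluoroborate at C7 (zwitterion, not isolated) | C[C@@H]1C(=O)O[C@H](C[C@H]1CC/C(C)=C/CCC(C)=[O+]O[Si](C)(C)C(C)(C)C)[C@@](C)(O[Si](CC)(CC)CC)C/C=C/[B-](F)(F)OC | intermediate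
34 | (1R,3R,4S,6E,8S,11E,15S)-8-[(tert-butyldimethylsilyl)peroxy]-4-[(triethylsilyl)oxy]cembra-6,11-dien-16,3-olide | C[C@@H]1C(=O)O[C@@H]2C[C@H]1CC/C(C)=C/CC[C@](C)(OO[Si](C)(C)C(C)(C)C)/C=C/C[C@]2(C)O[Si](CC)(CC)CC | intermediate
35 | (1R,3R,4S,6E,8S,11S,12S,15S)-8-[(tert-butyldimethylsilyl)peroxy]-11,12-epoxy-4-[(triethylsilyl)oxy]cembr-6-en-16,3-olide | C[C@@H]1C(=O)O[C@@H]2C[C@H]1CC[C@]1(C)O[C@H]1CC[C@](C)(OO[Si](C)(C)C(C)(C)C)/C=C/C[C@]2(C)O[Si](CC)(CC)CC | intermediate
36 | CNP0297487.4, (1R,3R,4S,6E,8S,11S,12S,15S)-11,12-epoxy-8-hydroperoxy-4-hydroxycembr-6-en-16,3-olide | C[C@@H]1C(=O)O[C@@H]2C[C@H]1CC[C@]1(C)O[C@H]1CC[C@](C)(OO)/C=C/C[C@]2(C)O | target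

Total step count: 23. Longest linear sequence: 20 steps (steps 4–23); steps 1–3 make the vinyl iodide 7.

Steps most likely to fail

Step 21. What may go wrong: after ionisation the peroxide rearranges or fragments faster than C7 attacks, the chains oligomerise instead of closing the ring, or the cation is attacked on the wrong face. Fallback with known reactions, setting out from 27 and returning at 34: semihydrogenation of the alkyne (H2, Pd/CaCO3 poisoned with Pb(OAc)2, quinoline) gives the allyl compound F1; ketal hydrolysis (PPTS, acetone/H2O) gives the methyl ketone F2; CH2=CHMgBr with CeCl3 at −78 °C adds to the ketone in preference to the lactone and gives the tertiary vinyl carbinol F3 as both C8 epimers; ring-closing metathesis with the second-generation Grubbs catalyst at high dilution closes the 14-membered ring at C6=C7 and gives the macrocyclic tertiary allylic alcohol F4; acid-catalysed exchange of the tertiary allylic hydroxyl with concentrated H2O2 (cat. H2SO4, Et2O, 0 °C) gives the macrocyclic hydroperoxide F5, and TBSCl/imidazole then gives 34 after separation of C8 epimers and alkene isomers. This detour gives up control of C8 and risks allylic transposition during the exchange.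

Step 19. What may go wrong: the boron hydrides reduce the O–O bond or strip the peroxide silyl group before the alkyne is consumed. Fallback, setting out from 27 and returning at 30: the alkyne is first semihydrogenated to the allyl compound F1 (as above); the ketal is perhydrolysed to the hydroperoxy ketal F6 and silylated to the silylperoxy ketal F7 as in steps 17 and 18; the alkenylboronate is then made without any hydride by cross-metathesis of F7 with vinylboronic acid pinacol ester (second-generation Grubbs catalyst, CH2Cl2, 40 °C), a reaction type that tolerates dialkyl peroxides and favours the (E)-alkenylboronate.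

Step 22. What may go wrong: the conformation of the macrocycle overrides the catalyst so that oxygen reaches the wrong face of C11=C12, or the silyl peroxide is hydrolysed in the basic medium. Fallback, setting out from 34 and returning at 35: bromohydrin formation (NBS, THF/H2O, 0 °C; bromine at C11, hydroxyl at the tertiary C12, anti addition) gives the bromohydrin F8, and ring closure with DBU (CH2Cl2, rt) gives the epoxide. Because the epoxide oxygen ends on the face opposite to the one the electrophile attacked, this two-step route delivers the face that a direct substrate-controlled epoxidation does not.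

Further compounds
F1 | step 21 | (3S,4R,6R)-4-[(3E)-7,7-dimethoxy-3-methyloct-3-en-1-yl]-3-methyl-6-[(2S)-2-[(triethylsilyl)oxy]pent-4-en-2-yl]oxan-2-one | C[C@@H]1C(=O)O[C@H](C[C@H]1CC/C(C)=C/CCC(C)(OC)OC)[C@@](C)(O[Si](CC)(CC)CC)CC=C
F2 | step 21 | (3S,4R,6R)-3-methyl-4-[(3E)-3-methyl-7-oxooct-3-en-1-yl]-6-[(2S)-2-[(triethylsilyl)oxy]pent-4-en-2-yl]oxan-2-one | C[C@@H]1C(=O)O[C@H](C[C@H]1CC/C(C)=C/CCC(C)=O)[C@@](C)(O[Si](CC)(CC)CC)CC=C
F3 | step 21 | (3S,4R,6R)-4-[(3E)-7-hydroxy-3,7-dimethylnona-3,8-dien-1-yl]-3-methyl-6-[(2S)-2-[(triethylsilyl)oxy]pent-4-en-2-yl]oxan-2-one (both C8 epimers) | C[C@@H]1C(=O)O[C@H](C[C@H]1CC/C(C)=C/CCC(C)(O)C=C)[C@@](C)(O[Si](CC)(CC)CC)CC=C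
F4 | step 21 | (1R,3R,4S,6E,11E,15S)-8-hydroxy-4-[(triethylsilyl)oxy]cembra-6,11-dien-16,3-olide (both C8 epimers) | C[C@@H]1C(=O)O[C@@H]2C[C@H]1CC/C(C)=C/CCC(C)(O)/C=C/C[C@]2(C)O[Si](CC)(CC)CC
F5 | step 21 | (1R,3R,4S,6E,11E,15S)-8-hydroperoxy-4-[(triethylsilyl)oxy]cembra-6,11-dien-16,3-olide (both C8 epimers) | C[C@@H]1C(=O)O[C@@H]2C[C@H]1CC/C(C)=C/CCC(C)(OO)/C=C/C[C@]2(C)O[Si](CC)(CC)CC
F6 | step 19 | (3S,4R,6R)-4-[(3E)-7-hydroperoxy-7-methoxy-3-methyloct-3-en-1-yl]-3-methyl-6-[(2S)-2-[(triethylsilyl)oxy]pent-4-en-2-yl]oxan-2-one (both C8 epimers) | C[C@@H]1C(=O)O[C@H](C[C@H]1CC/C(C)=C/CCC(C)(OC)OO)[C@@](C)(O[Si](CC)(CC)CC)CC=C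
F7 | step 19 | tert-butyldimethylsilyl peroxide of F6 (both C8 epimers) | C[C@@H]1C(=O)O[C@H](C[C@H]1CC/C(C)=C/CCC(C)(OC)OO[Si](C)(C)C(C)(C)C)[C@@](C)(O[Si](CC)(CC)CC)CC=C
F8 | step 22 | (1R,3R,4S,6E,8S,11R,12S,15S)-11-bromo-8-[(tert-butyldimethylsilyl)peroxy]-12-hydroxy-4-[(triethylsilyl)oxy]cembr-6-en-16,3-olide | C[C@@H]1C(=O)O[C@@H]2C[C@H]1CC[C@](C)(O)[C@H](Br)CC[C@](C)(OO[Si](C)(C)C(C)(C)C)/C=C/C[C@]2(C)O[Si](CC)(CC)CC
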